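Ring A (C1–C4 plus C5 and C10) is annulated onto a carvone-derived ring B in one flask. The allylic alcohol 12, whose C1–O bond, C10=C5 enone and C9 ketone are in place, adds to but-2-yne under gold catalysis. The enol ether undergoes Claisen rearrangement, which forges C4–C5 at the quaternary C5 anti to the C7 isopropenyl group and unveils a C1=C10 α-methylene ketone. Base then closes C1–C2 by Michael addition of the new C3 methyl ketone. The step exploits the butanone-like C2–C3(O)–C4(C15) unit of ring A and the 1,5-relationship of the C3 and C9 oxygens. Thermodynamic reduction, two esterifications and C8 oxidation finish.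

Key step: step 8

Remark 1: eremophilane numbering is used throughout (ring A: C1–C5, C10; ring B: C5–C10; C11–C13 isopropenyl on C7; C14 methyl on C5; C15 methyl on C4); β is the decalin face that carries C14.
Remark 2: the carbinol centre C5 in 5–11 and the centre C8 in 9–22 are drawn as the expected major epimers; both become trigonal later (step 7 and step 13), so minor epimers converge.

Step 1
Reactants: 1 (R)-(−)-carvone; 2 hydrogen peroxide
Product: 3 (1R,4R,6R)-1-methyl-4-(prop-1-en-2-yl)-7-oxabicyclo[4.1.0]heptan-2-one (carvone oxide)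
Conditions: 30% aq. H2O2, NaOH (cat.), MeOH, 0 °C
Reagents that add atoms: hydrogen peroxide, OO
Why: Weitz–Scheffer nucleophilic epoxidation touches only the enone, and hydroperoxide should add to the β-carbon (later C9) anti to the isopropenyl group, so the epoxide is trans to it.

Step 2
Reactants: 3 carvone oxide; 4 methyllithium
Product: 5 (1R,2S,4R,6R)-1,2-dimethyl-4-(prop-1-en-2-yl)-7-oxabicyclo[4.1.0]heptan-2-ol
Conditions: MeLi, THF, −78 °C; then H2O
Reagents that add atoms: methyllithium, [Li]C
Why: 1,2-addition of MeLi to the ketone, expected anti to the epoxide oxygen, installs C14 on the future C5; the carbinol configuration is erased in step 7.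

Step 3
Reactants: 5 epoxy alcohol
Product: 6 (1S,3R,5R)-1-methyl-2-methylidene-5-(prop-1-en-2-yl)cyclohexane-1,3-diol
Conditions: LiN(i-Pr)2 (3.5 equiv), THF, 0 °C to 45 °C; then H2O
Reagents that add atoms: none
Why: Base-promoted epoxide-to-allylic-alcohol isomerisation (syn β-elimination) should remove a proton from the C1 methyl group and open the C10–O bond, giving the exocyclic alkene with C9–O retained; C5 carries no hydrogen.

Step 4
Reactants: 6 allylic diol
Product: 7 (3S,5S)-3-hydroxy-3-methyl-2-methylidene-5-(prop-1-en-2-yl)cyclohexan-1-one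
Conditions: MnO2, CH2Cl2, 25 °C
Reagents that add atoms: none
Why: MnO2 oxidises only the secondary allylic alcohol at C9; the tertiary alcohol cannot be oxidised and the isolated alkene is inert.

Step 5
Reactants: 7 α-methylene hydroxy ketone; 8 2-(phenylsulfonyl)-3-phenyloxaziridine (Davis oxaziridine)
Product: 9 (3S,5R,6R)-3,6-dihydroxy-3-methyl-2-methylidene-5-(prop-1-en-2-yl)cyclohexan-1-one
Conditions: KN(SiMe3)2 (2.2 equiv), THF, −78 °C; then 8, −78 °C; then H2O
Reagents that add atoms: Davis oxaziridine, O=S(=O)(N1OC1c1ccccc1)c1ccccc1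
Why: Davis enolate hydroxylation; C8 is the only enolisable position, and oxygen should enter anti to the neighbouring isopropenyl group (this centre is oxidised in step 13).

Step 6
Reactants: 9 α-hydroxy ketone; 10 4-methoxybenzyl bromide
Product: 11 (3S,5R,6R)-3-hydroxy-6-[(4-methoxyphenyl)methoxy]-3-methyl-2-methylidene-5-(prop-1-en-2-yl)cyclohexan-1-one
Conditions: PMBBr, Ag2O, CH2Cl2, 25 °C, dark
Reagents that add atoms: 4-methoxybenzyl bromide, COc1ccc(CBr)cc1
Why: Silver-oxide-mediated Williamson etherification under non-basic conditions alkylates the secondary hydroxyl and leaves the hindered tertiary one; a benzyl-type ether cannot migrate between the C8 and C9 oxygens in later enolate steps.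

Step 7
Reactants: 11 tertiary allylic alcohol
Product: 12 (5R,6R)-2-(hydroxymethyl)-6-[(4-methoxyphenyl)methoxy]-3-methyl-5-(prop-1-en-2-yl)cyclohex-2-en-1-one
Conditions: Re2O7 (3 mol %), CH2Cl2, 0 °C
Reagents that add atoms: none
Why: Rhenium-oxo-catalysed 1,3-transposition of an allylic alcohol ([3,3] shift of the allyl perrhenate) should run under thermodynamic control to the primary alcohol, because C10=C5 becomes tetrasubstituted, endocyclic and conjugated.

Step 8
Reactants: 12 primary allylic alcohol; 13 but-2-yne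
Product: 16 8α-[(4-methoxyphenyl)methoxy]-10βH-eremophil-11-ene-3,9-dione, via enol ether 14 (not isolated), via methylene diketone 15 (not isolated)
Conditions: 13 (5 equiv), (IPr)AuNTf2 (3 mol %; IPr = 1,3-bis(2,6-diisopropylphenyl)imidazol-2-ylidene), toluene, sealed tube, 60 °C then 130 °C; then KOt-Bu (0.3 equiv), t-BuOH, 25 °C
Reagents that add atoms: but-2-yne, CC#CC
Why: Monovalent gold activates but-2-yne for anti addition of the primary hydroxyl of 12 (the known gold-catalysed hydroalkoxylation–Claisen tandem of allylic alcohols and internal alkynes), and because the alkyne is symmetrical only the (Z)-but-2-en-2-yl ether 14 can form; its chair-like [3,3]-sigmatropic shift breaks C1–O and makes C4–C5, giving the α-methylene ketone 15. The new bond should enter C5 axially on the face anti to the equatorial C7 isopropenyl group (the preference known from conjugate additions to 5-substituted cyclohexenones), which sets the quaternary centre with C14 syn to the isopropenyl group. KOt-Bu then enolises the C2 methyl group of the new ketone, which adds to C1 of the exocyclic enone in a 6-endo-trig intramolecular Michael addition that closes ring A; the Claisen step closes no ring. C4 and C10 are α to carbonyl groups and should equilibrate under the same base to the equatorial C15 methyl group and the cis ring fusion, the latter favoured because the trans-fused isomer would hold C14 and the isopropenyl group syn-diaxial. Chemoselectivity rests on the alkynophilicity of gold (the isopropenyl group is untouched), and regioselectivity on the concerted shift, which can only deliver C4 to C5.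

Step 9
Reactants: 16 diketone
Product: 17 8α-[(4-methoxyphenyl)methoxy]-10βH-eremophil-11-ene-3α,9β-diol
Conditions: Al(Oi-Pr)3 (4 equiv), i-PrOH, 85 °C, closed vessel, 48 h
Reagents that add atoms: none
Why: Meerwein–Ponndorf–Verley reduction under equilibrating conditions (acetone kept in the vessel) should give the thermodynamic equatorial alcohols, 3α-OH avoiding the syn-diaxial contact with C14 and 9β-OH that with C4.

Step 10
Reactants: 17 diol; 18 (E)-2-methylbut-2-enoyl chloride (tigloyl chloride)
Product: 19 9β-hydroxy-8α-[(4-methoxyphenyl)methoxy]-10βH-eremophil-11-en-3α-yl (2E)-2-methylbut-2-enoate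
Conditions: 18 (1.1 equiv), pyridine, DMAP (cat.), CH2Cl2, 0 °C
Reagents that add atoms: tigloyl chloride, C/C=C(\C)C(Cl)=O
Why: Site-selective acylation: C3–OH has one substituted neighbour, whereas C9–OH is flanked by the C8 ether and the ring-fusion carbon; the (E) geometry comes from the reagent.

Step 11
Reactants: 19 mono-tiglate; 20 3-methylbut-2-enoyl chloride (senecioyl chloride)
Product: 21 8α-[(4-methoxyphenyl)methoxy]-9β-[(3-methylbut-2-enoyl)oxy]-10βH-eremophil-11-en-3α-yl (2E)-2-methylbut-2-enoate
Conditions: 20 (3 equiv), pyridine, DMAP, CH2Cl2, 40 °C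
Reagents that add atoms: senecioyl chloride, CC(C)=CC(Cl)=O
Why: Acylpyridinium-mediated esterification of the hindered equatorial C9–OH; pyridine in place of a trialkylamine limits vinylketene formation and deconjugation of the acyl group.

Step 12
Reactants: 21 diester ether
Product: 22 8α-hydroxy-9β-[(3-methylbut-2-enoyl)oxy]-10βH-eremophil-11-en-3α-yl (2E)-2-methylbut-2-enoate
Conditions: DDQ, CH2Cl2–pH 7 buffer, 0 °C
Reagents that add atoms: none
Why: Oxidative cleavage of the 4-methoxybenzyl ether by DDQ is neutral, so the esters, the alkenes and the position of the C9 acyl group should be unaffected.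

Step 13
Reactants: 22 hydroxy diester
Product: 23 (3R,4R,5R,7R,9R,10S)-9-[(3-methylbut-2-enoyl)oxy]-8-oxoeremophil-11-en-3-yl (2E)-2-methylbut-2-enoate (CNP0375730.1)
Conditions: Dess–Martin periodinane, NaHCO3, CH2Cl2, 0 °C to 25 °C
Reagents that add atoms: none
Why: Buffered Dess–Martin oxidation forms the C8 ketone without base, so C7 and C9 (both α to the new ketone) keep their configuration and the isopropenyl group does not move into conjugation.

Compound list
1 | (R)-(−)-carvone | CC1=CC[C@H](CC1=O)C(C)=C | starting material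
2 | hydrogen peroxide | OO | starting material
3 | (1R,4R,6R)-1-methyl-4-(prop-1-en-2-yl)-7-oxabicyclo[4.1.0]heptan-2-one | C[C@@]12O[C@@H]1C[C@@H](C(C)=C)CC2=O | intermediate
4 | methyllithium | [Li]C | starting material
5 | (1R,2S,4R,6R)-1,2-dimethyl-4-(prop-1-en-2-yl)-7-oxabicyclo[4.1.0]heptan-2-ol | C[C@@]12O[C@@H]1C[C@@H](C(C)=C)C[C@]2(C)O | intermediate
6 | (1S,3R,5R)-1-methyl-2-methylidene-5-(prop-1-en-2-yl)cyclohexane-1,3-diol | C=C1[C@H](O)C[C@@H](C(C)=C)C[C@]1(C)O | intermediate
7 | (3S,5S)-3-hydroxy-3-methyl-2-methylidene-5-(prop-1-en-2-yl)cyclohexan-1-one | C=C1C(=O)C[C@@H](C(C)=C)C[C@]1(C)O | intermediate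
8 | 2-(phenylsulfonyl)-3-phenyloxaziridine (Davis oxaziridine, racemic) | O=S(=O)(N1OC1c1ccccc1)c1ccccc1 | starting material
9 | (3S,5R,6R)-3,6-dihydroxy-3-methyl-2-methylidene-5-(prop-1-en-2-yl)cyclohexan-1-one | C=C1C(=O)[C@H](O)[C@@H](C(C)=C)C[C@]1(C)O | intermediate
10 | 4-methoxybenzyl bromide | COc1ccc(CBr)cc1 | starting material
11 | (3S,5R,6R)-3-hydroxy-6-[(4-methoxyphenyl)methoxy]-3-methyl-2-methylidene-5-(prop-1-en-2-yl)cyclohexan-1-one | C=C1C(=O)[C@H](OCc2ccc(OC)cc2)[C@@H](C(C)=C)C[C@]1(C)O | intermediate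
12 | (5R,6R)-2-(hydroxymethyl)-6-[(4-methoxyphenyl)methoxy]-3-methyl-5-(prop-1-en-2-yl)cyclohex-2-en-1-one | OCC1=C(C)C[C@H](C(C)=C)[C@@H](OCc2ccc(OC)cc2)C1=O | intermediate
13 | but-2-yne | CC#CC | starting material
14 | (5R,6R)-2-{[(2Z)-but-2-en-2-yloxy]methyl}-6-[(4-methoxyphenyl)methoxy]-3-methyl-5-(prop-1-en-2-yl)cyclohex-2-en-1-one | C/C=C(/C)OCC1=C(C)C[C@H](C(C)=C)[C@@H](OCc2ccc(OC)cc2)C1=O | intermediate (not isolated)
15 | 6-[(4-methoxyphenyl)methoxy]-3-methyl-2-methylidene-3-(3-oxobutan-2-yl)-5-(prop-1-en-2-yl)cyclohexan-1-one; C4–C5 bond anti to the isopropenyl group, C15 anti to C14 (kinetic C4 epimer) | C=C1C(=O)[C@H](OCc2ccc(OC)cc2)[C@@H](C(C)=C)C[C@]1(C)[C@H](C)C(C)=O | intermediate (not isolated)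
16 | 8α-[(4-methoxyphenyl)methoxy]-10βH-eremophil-11-ene-3,9-dione (4β,5β-dimethyl, 7β-isopropenyl) | C=C(C)[C@H]1C[C@@]2(C)[C@H](CCC(=O)[C@@H]2C)C(=O)[C@@H]1OCc1ccc(OC)cc1 | intermediate
17 | 8α-[(4-methoxyphenyl)methoxy]-10βH-eremophil-11-ene-3α,9β-diol | C=C(C)[C@H]1C[C@@]2(C)[C@H](CC[C@@H](O)[C@@H]2C)[C@@H](O)[C@@H]1OCc1ccc(OC)cc1 | intermediate
18 | (E)-2-methylbut-2-enoyl chloride (tigloyl chloride) | C/C=C(\C)C(Cl)=O | starting material
19 | 9β-hydroxy-8α-[(4-methoxyphenyl)methoxy]-10βH-eremophil-11-en-3α-yl (2E)-2-methylbut-2-enoate | C=C(C)[C@H]1C[C@@]2(C)[C@H](CC[C@@H](OC(=O)/C(C)=C/C)[C@@H]2C)[C@@H](O)[C@@H]1OCc1ccc(OC)cc1 | intermediate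
20 | 3-methylbut-2-enoyl chloride (senecioyl chloride) | CC(C)=CC(Cl)=O | starting material
21 | 8α-[(4-methoxyphenyl)methoxy]-9β-[(3-methylbut-2-enoyl)oxy]-10βH-eremophil-11-en-3α-yl (2E)-2-methylbut-2-enoate | C=C(C)[C@H]1C[C@@]2(C)[C@H](CC[C@@H](OC(=O)/C(C)=C/C)[C@@H]2C)[C@@H](OC(=O)C=C(C)C)[C@@H]1OCc1ccc(OC)cc1 | intermediate
22 | 8α-hydroxy-9β-[(3-methylbut-2-enoyl)oxy]-10βH-eremophil-11-en-3α-yl (2E)-2-methylbut-2-enoate | C=C(C)[C@H]1C[C@@]2(C)[C@H](CC[C@@H](OC(=O)/C(C)=C/C)[C@@H]2C)[C@@H](OC(=O)C=C(C)C)[C@@H]1O | intermediate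
23 | (3R,4R,5R,7R,9R,10S)-9-[(3-methylbut-2-enoyl)oxy]-8-oxoeremophil-11-en-3-yl (2E)-2-methylbut-2-enoate (CNP0375730.1) | C=C(C)[C@H]1C[C@@]2(C)[C@H](CC[C@@H](OC(=O)/C(C)=C/C)[C@@H]2C)[C@@H](OC(=O)C=C(C)C)C1=O | target

Total step count: 13. Longest linear sequence: 13 steps (the route is fully linear from 1).

Steps most likely to fail

Step 8. The hydroalkoxylation may be slow, the sigmatropic shift may show poor facial selectivity at C5, or the exocyclic enone may oligomerise before ring closure. The fallback sets out from 11 and comes back at 16, making the two bonds in separate operations. Compound 11 is heated with methyl 3-oxopentanoate and DBU in MeCN at 60 °C; conjugate addition to the exocyclic enone and loss of the tertiary hydroxyl (SN2′ alkylation) should form C1–C2 and give methyl 2-{[(4R,5R)-5-[(4-methoxyphenyl)methoxy]-2-methyl-6-oxo-4-(prop-1-en-2-yl)cyclohex-1-en-1-yl]methyl}-3-oxopentanoate F1. Krapcho dealkoxycarbonylation (LiCl, wet DMSO, 140 °C) then gives (5R,6R)-6-[(4-methoxyphenyl)methoxy]-3-methyl-2-(3-oxopentyl)-5-(prop-1-en-2-yl)cyclohex-2-en-1-one F2. KOt-Bu in t-BuOH closes C4–C5 by intramolecular Michael addition of the ethyl ketone to the β,β-disubstituted enone (axial attack anti to the isopropenyl group) and equilibrates C4 and C10, returning 16.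

Step 9. Hydride transfer to the hindered C9 carbonyl may be too slow for equilibrium to be reached, or aluminium enolates may trigger aldol side reactions. The fallback sets out from 16 and comes back at 17. LiBH(s-Bu)3 in THF at −78 °C to 0 °C reduces both ketones by equatorial attack to the diaxial diol 8α-[(4-methoxyphenyl)methoxy]-10βH-eremophil-11-ene-3β,9α-diol F3. Catalytic (C5Ph5)Ru(CO)2Cl with KOt-Bu in toluene at 70 °C then epimerises both carbinol centres by reversible hydrogen transfer to the equatorial diol 17.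

Step 5. The cross-conjugated enolate may undergo Michael self-condensation with exocyclic enone that is not yet deprotonated, or add to the sulfonimine by-product. The fallback sets out from 7 and comes back at 9. Mn(OAc)3 in benzene at reflux acetoxylates the α′ position (C8) of the enone to give (3S,5R,6R)-6-acetoxy-3-hydroxy-3-methyl-2-methylidene-5-(prop-1-en-2-yl)cyclohexan-1-one F4; K2CO3 in MeOH at 0 °C removes the acetyl group and returns 9.

Further compounds
F1 | step 8 | methyl 2-{[(4R,5R)-5-[(4-methoxyphenyl)methoxy]-2-methyl-6-oxo-4-(prop-1-en-2-yl)cyclohex-1-en-1-yl]methyl}-3-oxopentanoate (both epimers at the keto ester carbon) | CCC(=O)C(CC1=C(C)C[C@H](C(C)=C)[C@@H](OCc2ccc(OC)cc2)C1=O)C(=O)OC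
F2 | step 8 | (5R,6R)-6-[(4-methoxyphenyl)methoxy]-3-methyl-2-(3-oxopentyl)-5-(prop-1-en-2-yl)cyclohex-2-en-1-one | CCC(=O)CCC1=C(C)C[C@H](C(C)=C)[C@@H](OCc2ccc(OC)cc2)C1=O
F3 | step 9 | 8α-[(4-methoxyphenyl)methoxy]-10βH-eremophil-11-ene-3β,9α-diol | C=C(C)[C@H]1C[C@@]2(C)[C@H](CC[C@H](O)[C@@H]2C)[C@H](O)[C@@H]1OCc1ccc(OC)cc1
F4 | step 5 | (3S,5R,6R)-6-acetoxy-3-hydroxy-3-methyl-2-methylidene-5-(prop-1-en-2-yl)cyclohexan-1-one | C=C1C(=O)[C@H](OC(C)=O)[C@@H](C(C)=C)C[C@]1(C)O
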